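**Strategy.** Everything rests on breaking the C9–C10 bond of ring B. The quaternary carbon C9, whose neighbours are a methyl, the arylmethyl arm, C8 and the ring-fusion carbon C10, is masked as a 1,1-disubstituted olefin. This olefin is tied through the Roche-ester-derived C8 methine to a ring-A cyclohexenyl ketone. In one operation, hydrogen-atom transfer from an iron hydride makes the C9 methyl and a tertiary radical, which closes ring B onto C10 and relays the C8 configuration to C9 and C10. The open-chain precursor is assembled from an aryllithium, a Roche-ester allyl bromide and a cyclohexenyl Weinreb amide. Afterwards the C6 ketone becomes the C5=C6 olefin and the arene the hydroxy-methoxyquinone.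

Key step: step 10

Remark on numbering: decalin carbons carry terpenoid numbers (C1–C3 ring-A CH2 groups, C4 the gem-dimethyl carbon, C5 and C10 the ring fusion, C6 and C7 in ring B, C8 the methine with a methyl, C9 the quaternary carbon); Ar = 2,3,5,6-tetramethoxyphenyl.

Remark on the chemistry: the ester carbon of the (S)-Roche ester becomes C9 and its CH2OH carbon becomes C7, so the purchased centre is C8 with the configuration of the target (8S,9R,10S). Organometallic and enolate steps are taken as quenched with water.

Remark on design: the olefin–arene part is made by allylic substitution with an aryllithium, so no configurationally labile α-methyl ketone and no benzylic Grignard reagent is needed.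

Step 1
Reactants: 1 methyl (S)-3-hydroxy-2-methylpropanoate
Product: 2 methyl (S)-3-[(tert-butyldimethylsilyl)oxy]-2-methylpropanoate
Conditions: TBSCl, imidazole, CH2Cl2, 0 °C to rt
Reagents that add atoms: tert-butyldimethylsilyl chloride, CC(C)(C)[Si](C)(C)Cl
Why: Imidazole-promoted silyl ether formation at the primary alcohol is fast and non-basic, so the α-stereocentre of the ester is not touched.

Step 2
Reactants: 2 methyl (S)-3-[(tert-butyldimethylsilyl)oxy]-2-methylpropanoate
Product: 4 tert-butyldimethyl{[(2R)-2-methyl-3-[(trimethylsilyl)methyl]but-3-en-1-yl]oxy}silane, via bis(silylmethyl) carbinol 3 (not isolated)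
Conditions: Me3SiCH2MgCl (3.5 equiv), anhydrous CeCl3 (3.5 equiv), THF, −78 °C to rt; H2O; then SiO2, CH2Cl2, rt
Reagents that add atoms: (trimethylsilyl)methylmagnesium chloride, C[Si](C)(C)C[Mg]Cl
Why: Cerium-mediated double addition of the silylmethyl Grignard reagent to the ester, then Peterson elimination of one β-hydroxysilane arm on silica, turns the ester carbon into the future C9 with its =CH2 and CH2Si arms; the weakly basic organocerium species should not enolise next to C8, whose descriptor changes from S to R by priority only.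

Step 3
Reactants: 4 tert-butyldimethyl{[(2R)-2-methyl-3-[(trimethylsilyl)methyl]but-3-en-1-yl]oxy}silane
Product: 5 {[(2R)-3-(bromomethyl)-2-methylbut-3-en-1-yl]oxy}(tert-butyl)dimethylsilane
Conditions: NBS (1.0 equiv), propylene oxide, CH2Cl2, −78 to 0 °C, dark
Reagents that add atoms: N-bromosuccinimide, O=C1CCC(=O)N1Br
Why: Electrophilic bromodesilylation of the allylsilane (SE2′) gives the allyl bromide without regiochemical ambiguity because the allyl unit is 2-substituted, and the silyl ether and the stereocentre are spectators.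

Step 4
Reactants: 6 1,2,4,5-tetramethoxybenzene; 5 {[(2R)-3-(bromomethyl)-2-methylbut-3-en-1-yl]oxy}(tert-butyl)dimethylsilane
Product: 8 tert-butyldimethyl{[(2R)-2-methyl-3-(2,3,5,6-tetramethoxybenzyl)but-3-en-1-yl]oxy}silane, via aryllithium 7 (not isolated)
Conditions: 6, n-BuLi, THF, 0 °C to rt; then CuBr·SMe2 (10 mol%), 5, −78 °C to rt
Reagents that add atoms: none
Why: Directed ortho-lithiation of 6 between two methoxy groups followed by copper-catalysed allylic substitution forms the aryl–CH2 bond; SN2 and SN2′ attack give the same product because the two CH2 termini of the allyl unit are equivalent.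

Step 5
Reactants: 8 tert-butyldimethyl{[(2R)-2-methyl-3-(2,3,5,6-tetramethoxybenzyl)but-3-en-1-yl]oxy}silane
Product: 9 (2R)-2-methyl-3-(2,3,5,6-tetramethoxybenzyl)but-3-en-1-ol
Conditions: TBAF, THF, 0 °C to rt; H2O
Reagents that add atoms: none
Why: Fluoride-induced desilylation is orthogonal to the aryl methyl ethers and the olefin.

Step 6
Reactants: 9 (2R)-2-methyl-3-(2,3,5,6-tetramethoxybenzyl)but-3-en-1-ol
Product: 10 3-[(3R)-4-iodo-3-methyl-2-methylidenebutyl]-1,2,4,5-tetramethoxybenzene
Conditions: I2, PPh3, imidazole, CH2Cl2, 0 °C to rt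
Reagents that add atoms: iodine, II
Why: Appel-type iodination converts the primary alcohol into the iodide by SN2 at CH2 under neutral conditions that spare the electron-rich arene, the olefin and the neighbouring stereocentre.

Step 7
Reactants: 11 2,2-dimethylcyclohexanone
Product: 13 6,6-dimethylcyclohex-1-en-1-yl trifluoromethanesulfonate, via lithium enolate 12 (not isolated)
Conditions: LDA (commercial solution), THF, −78 °C; PhNTf2, −78 °C to rt; H2O
Reagents that add atoms: N-phenylbis(trifluoromethanesulfonimide), O=S(=O)(N(c1ccccc1)S(=O)(=O)C(F)(F)F)C(F)(F)F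
Why: The ketone has a single enolisable side, so enolate formation and O-triflation (enol triflate synthesis) can give only this vinyl triflate.

Step 8
Reactants: 13 6,6-dimethylcyclohex-1-en-1-yl trifluoromethanesulfonate
Product: 14 N-methoxy-N,6,6-trimethylcyclohex-1-ene-1-carboxamide
Conditions: Pd(OAc)2 (5 mol%), dppp (6 mol%), CO (1 atm), MeNH(OMe)·HCl, Et3N, DMF, 60 °C
Reagents that add atoms: carbon monoxide, [C-]#[O+]; N,O-dimethylhydroxylamine hydrochloride, CNOC.Cl
Why: Palladium-catalysed aminocarbonylation of the vinyl triflate (oxidative addition, CO insertion, capture of the acyl-palladium by the hydroxylamine) gives the Weinreb amide directly.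

Step 9
Reactants: 10 3-[(3R)-4-iodo-3-methyl-2-methylidenebutyl]-1,2,4,5-tetramethoxybenzene; 14 N-methoxy-N,6,6-trimethylcyclohex-1-ene-1-carboxamide
Product: 17 (3S)-1-(6,6-dimethylcyclohex-1-en-1-yl)-3-methyl-4-(2,3,5,6-tetramethoxybenzyl)pent-4-en-1-one, via alkyllithium 15 (not isolated), via tetrahedral lithium adduct 16 (not isolated)
Conditions: 10, t-BuLi (2.1 equiv), Et2O–pentane, −78 °C; then 14, THF, −78 to −20 °C; H2O
Reagents that add atoms: none
Why: Iodine–lithium exchange at −78 °C should outrun any deprotonation of the arene or the ArCH2 group, and the primary alkyllithium adds once to the amide (Weinreb ketone synthesis) because the chelated tetrahedral adduct survives until the quench; C8 is not acidic and keeps its configuration.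

Step 10
Reactants: 17 (3S)-1-(6,6-dimethylcyclohex-1-en-1-yl)-3-methyl-4-(2,3,5,6-tetramethoxybenzyl)pent-4-en-1-one
Product: 18 (3S,4R,4aR)-3,4,8,8-tetramethyl-4-(2,3,5,6-tetramethoxybenzyl)octahydronaphthalen-1(2H)-one as both C8a (terpenoid C5) epimers; terpenoid descriptors 8S,9R,10R
Conditions: Fe(acac)3 (0.5 equiv), PhSiH3 (3 equiv), EtOH–(CH2OH)2 (5:1), 0.02 M, 60 °C
Reagents that add atoms: none
Why: Fe(acac)3 and PhSiH3 give an iron hydride that delivers a hydrogen atom to the CH2 terminus of the electron-rich 1,1-disubstituted olefin, which creates the C9 methyl C–H bond and a nucleophilic tertiary C9 radical; the radical adds to the enone β-carbon C10, and the resulting C5 α-keto radical is reduced to the enolate and protonated by ethanol. The closest known reaction type is the iron-hydride hydrogen-atom-transfer reductive olefin–enone coupling (radical conjugate addition), used here intramolecularly. Ring B closes in the 6-endo-trig mode, preferred over 5-exo attack at C5 because the nucleophilic radical is polarity-matched with the β-carbon and 5-exo closure would leave an unstabilised secondary radical at C10. C9 is controlled by the purchased C8 stereocentre through a chair-like transition state that keeps the C8 methyl and the bulky arylmethyl group equatorial and the new C9 methyl axial; C10 is controlled by the E-geometry of the ring-A enone, which holds C1 equatorial and so leaves H10 axial and cis to the arylmethyl group. The step needs chemoselective hydrogen-atom transfer to the isolated olefin in the presence of the enone and the arene, which the higher electron density of that olefin secures, and high dilution keeps the coupling intramolecular. C5 arises as an epimer mixture that the next step erases.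

Step 11
Reactants: 18 (3S,4R,4aR)-3,4,8,8-tetramethyl-4-(2,3,5,6-tetramethoxybenzyl)octahydronaphthalen-1(2H)-one
Product: 20 (3S,4R,4aS)-3,4,8,8-tetramethyl-4-(2,3,5,6-tetramethoxybenzyl)-2,3,4,4a,5,6,7,8-octahydronaphthalen-1-yl trifluoromethanesulfonate (C5=C6 enol triflate; 8S,9R,10S), via potassium enolate 19 (not isolated)
Conditions: KHMDS (0.95 equiv), THF, −78 °C to rt (equilibration); then N-(5-chloropyridin-2-yl)triflimide, −78 °C to rt; H2O
Reagents that add atoms: N-(5-chloropyridin-2-yl)bis(trifluoromethanesulfonimide), O=S(=O)(N(c1ccc(Cl)cn1)S(=O)(=O)C(F)(F)F)C(F)(F)F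
Why: With slightly less than one equivalent of base and warming, the enolates should equilibrate through proton exchange with residual ketone toward the more substituted C5=C6 enolate common to both C5 epimers, and O-sulfonylation (enol triflate formation) fixes it; C8, C9 and C10 are not enolisable and stay as set.

Step 12
Reactants: 20 C5=C6 enol triflate
Product: 21 3-{[(1R,2S,8aS)-1,2,5,5-tetramethyl-1,2,3,5,6,7,8,8a-octahydronaphthalen-1-yl]methyl}-1,2,4,5-tetramethoxybenzene
Conditions: Pd(OAc)2 (10 mol%), PPh3 (20 mol%), HCO2H, Bu3N, DMF, 60 °C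
Reagents that add atoms: none
Why: Palladium-catalysed formate hydrogenolysis of the vinyl triflate (oxidative addition, formate exchange, decarboxylation, C–H reductive elimination) replaces OTf by H without moving the C5=C6 double bond or touching the aryl ethers.

Step 13
Reactants: 21 3-{[(1R,2S,8aS)-1,2,5,5-tetramethyl-1,2,3,5,6,7,8,8a-octahydronaphthalen-1-yl]methyl}-1,2,4,5-tetramethoxybenzene
Product: 22 2,5-dimethoxy-3-{[(1R,2S,8aS)-1,2,5,5-tetramethyl-1,2,3,5,6,7,8,8a-octahydronaphthalen-1-yl]methyl}cyclohexa-2,5-diene-1,4-dione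
Conditions: CAN (2.5 equiv), MeCN–H2O (2:1), 0 °C
Reagents that add atoms: water, O
Why: Ceric ammonium nitrate oxidative demethylation of a para-dimethoxy pair gives the 2,5-dimethoxy-1,4-benzoquinone; either para pair of the symmetric arene leads to the same quinone, and the brief, cold oxidation should leave the trisubstituted olefin intact.

Step 14
Reactants: 22 2,5-dimethoxy-3-{[(1R,2S,8aS)-1,2,5,5-tetramethyl-1,2,3,5,6,7,8,8a-octahydronaphthalen-1-yl]methyl}cyclohexa-2,5-diene-1,4-dione
Product: 23 2-hydroxy-5-methoxy-3-{[(1R,2S,8aS)-1,2,5,5-tetramethyl-1,2,3,5,6,7,8,8a-octahydronaphthalen-1-yl]methyl}cyclohexa-2,5-diene-1,4-dione (target)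
Conditions: KOH (2 M aq.), MeOH, rt; then 1 M HCl, 0 °C
Reagents that add atoms: potassium hydroxide, [K+].[OH-]
Why: Addition–elimination of hydroxide on a vinylogous ester (selective saponification) is expected at the methoxy group next to the alkyl substituent, which is twisted out of conjugation and therefore the more electrophilic position, and the quinonolate formed resists a second attack; basic conditions avoid acid-triggered reactions of the C5=C6 olefin.

**Compound list**

1 | methyl (S)-3-hydroxy-2-methylpropanoate | COC(=O)[C@@H](C)CO | starting material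
2 | methyl (S)-3-[(tert-butyldimethylsilyl)oxy]-2-methylpropanoate | COC(=O)[C@@H](C)CO[Si](C)(C)C(C)(C)C | intermediate
3 | (3S)-4-[(tert-butyldimethylsilyl)oxy]-3-methyl-1-(trimethylsilyl)-2-[(trimethylsilyl)methyl]butan-2-ol (formed in the flask) | C[Si](C)(C)CC(O)(C[Si](C)(C)C)[C@@H](C)CO[Si](C)(C)C(C)(C)C | intermediate
4 | tert-butyldimethyl{[(2R)-2-methyl-3-[(trimethylsilyl)methyl]but-3-en-1-yl]oxy}silane | C[Si](C)(C)CC(=C)[C@@H](C)CO[Si](C)(C)C(C)(C)C | intermediate
5 | {[(2R)-3-(bromomethyl)-2-methylbut-3-en-1-yl]oxy}(tert-butyl)dimethylsilane | BrCC(=C)[C@@H](C)CO[Si](C)(C)C(C)(C)C | intermediate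
6 | 1,2,4,5-tetramethoxybenzene | COc1cc(OC)c(OC)cc1OC | starting material
7 | (2,3,5,6-tetramethoxyphenyl)lithium (formed in the flask) | COc1cc(OC)c(OC)c([Li])c1OC | intermediate
8 | tert-butyldimethyl{[(2R)-2-methyl-3-(2,3,5,6-tetramethoxybenzyl)but-3-en-1-yl]oxy}silane | COc1cc(OC)c(OC)c(CC(=C)[C@@H](C)CO[Si](C)(C)C(C)(C)C)c1OC | intermediate
9 | (2R)-2-methyl-3-(2,3,5,6-tetramethoxybenzyl)but-3-en-1-ol | COc1cc(OC)c(OC)c(CC(=C)[C@@H](C)CO)c1OC | intermediate
10 | 3-[(3R)-4-iodo-3-methyl-2-methylidenebutyl]-1,2,4,5-tetramethoxybenzene | COc1cc(OC)c(OC)c(CC(=C)[C@@H](C)CI)c1OC | intermediate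
11 | 2,2-dimethylcyclohexanone | CC1(C)CCCCC1=O | starting material
12 | lithium 6,6-dimethylcyclohex-1-en-1-olate (formed in the flask) | [Li]OC1=CCCCC1(C)C | intermediate
13 | 6,6-dimethylcyclohex-1-en-1-yl trifluoromethanesulfonate | CC1(C)CCCC=C1OS(=O)(=O)C(F)(F)F | intermediate
14 | N-methoxy-N,6,6-trimethylcyclohex-1-ene-1-carboxamide | CON(C)C(=O)C1=CCCCC1(C)C | intermediate
15 | [(2S)-2-methyl-3-(2,3,5,6-tetramethoxybenzyl)but-3-en-1-yl]lithium (formed in the flask) | COc1cc(OC)c(OC)c(CC(=C)[C@@H](C)C[Li])c1OC | intermediate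
16 | lithium (3S)-1-(6,6-dimethylcyclohex-1-en-1-yl)-1-[methoxy(methyl)amino]-3-methyl-4-(2,3,5,6-tetramethoxybenzyl)pent-4-en-1-olate (formed in the flask) | COc1cc(OC)c(OC)c(CC(=C)[C@@H](C)CC(O[Li])(N(C)OC)C2=CCCCC2(C)C)c1OC | intermediate
17 | (3S)-1-(6,6-dimethylcyclohex-1-en-1-yl)-3-methyl-4-(2,3,5,6-tetramethoxybenzyl)pent-4-en-1-one | COc1cc(OC)c(OC)c(CC(=C)[C@@H](C)CC(=O)C2=CCCCC2(C)C)c1OC | intermediate
18 | (3S,4R,4aR)-3,4,8,8-tetramethyl-4-(2,3,5,6-tetramethoxybenzyl)octahydronaphthalen-1(2H)-one, C8a (terpenoid C5) epimers | COc1cc(OC)c(OC)c(C[C@@]2(C)[C@@H]3CCCC(C)(C)C3C(=O)C[C@@H]2C)c1OC | intermediate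
19 | potassium (3S,4R,4aS)-3,4,8,8-tetramethyl-4-(2,3,5,6-tetramethoxybenzyl)-2,3,4,4a,5,6,7,8-octahydronaphthalen-1-olate (formed in the flask) | COc1cc(OC)c(OC)c(C[C@@]2(C)[C@@H]3CCCC(C)(C)C3=C(O[K])C[C@@H]2C)c1OC | intermediate
20 | (3S,4R,4aS)-3,4,8,8-tetramethyl-4-(2,3,5,6-tetramethoxybenzyl)-2,3,4,4a,5,6,7,8-octahydronaphthalen-1-yl trifluoromethanesulfonate | COc1cc(OC)c(OC)c(C[C@@]2(C)[C@@H]3CCCC(C)(C)C3=C(OS(=O)(=O)C(F)(F)F)C[C@@H]2C)c1OC | intermediate
21 | 3-{[(1R,2S,8aS)-1,2,5,5-tetramethyl-1,2,3,5,6,7,8,8a-octahydronaphthalen-1-yl]methyl}-1,2,4,5-tetramethoxybenzene | COc1cc(OC)c(OC)c(C[C@@]2(C)[C@@H]3CCCC(C)(C)C3=CC[C@@H]2C)c1OC | intermediate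
22 | 2,5-dimethoxy-3-{[(1R,2S,8aS)-1,2,5,5-tetramethyl-1,2,3,5,6,7,8,8a-octahydronaphthalen-1-yl]methyl}cyclohexa-2,5-diene-1,4-dione | COC1=CC(=O)C(OC)=C(C[C@@]2(C)[C@@H]3CCCC(C)(C)C3=CC[C@@H]2C)C1=O | intermediate
23 | 2-hydroxy-5-methoxy-3-{[(1R,2S,8aS)-1,2,5,5-tetramethyl-1,2,3,5,6,7,8,8a-octahydronaphthalen-1-yl]methyl}cyclohexa-2,5-diene-1,4-dione | COC1=CC(=O)C(O)=C(C[C@@]2(C)[C@@H]3CCCC(C)(C)C3=CC[C@@H]2C)C1=O | target

**Step count**

Total steps: 14. Longest linear sequence: 12 steps (1 to 23 through steps 1–6 and 9–14); steps 7–8 form the side branch to 14.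

**Steps most likely to fail, with fallbacks**

Step 10. The tertiary radical may lose a hydrogen atom from the neighbouring ArCH2 back to the metal (olefin migration into conjugation with the arene) or be reduced before it reaches C10. The chair preference that sets C9 may also be weak at 60 °C. The fallback sets out from 17. Markovnikov addition of anhydrous HBr (CH2Cl2, −78 °C) to the 1,1-disubstituted olefin should give the tertiary bromide F1. A tin hydride chain (Bu3SnH, Et3B/air, toluene, −78 to 0 °C) then generates the same C9 radical by bromine abstraction, without a metal hydride and at low temperature. 6-endo radical conjugate addition and hydrogen abstraction from tin return the route to 18.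

Step 11. Enolisation may settle on the C7 side instead of the hindered C5 methine, which after reduction would give the C6=C7 olefin. The fallback sets out from 18. Equilibration with NaOMe in MeOH should converge the C5 epimers on the trans-fused ketone F2. L-Selectride (THF, −78 °C) should attack from the equatorial direction and give the axial C6 alcohol F3. Dehydration with Martin sulfurane (CH2Cl2, rt) should proceed by anti elimination through the trans-diaxial H5/O6 arrangement. Loss of the tertiary H5 gives the more substituted olefin and relieves the syn-axial clash between the hydroxyl and the axial C4 methyl. The fallback bypasses 19 and 20 and comes back at 21.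

Step 9. Attack at the hindered, conjugated amide carbonyl may be slow, which would allow conjugate addition or proton transfer from the ArCH2 group to the alkyllithium. The fallback sets out from 14 and 10. Reduction of 14 with DIBAL-H (THF, −78 °C) should give the aldehyde F4. The alkyllithium 15, made from 10 as in step 9, adds 1,2 to it at −78 °C and gives the allylic alcohol F5 as inconsequential carbinol epimers. Oxidation with Dess–Martin periodinane (NaHCO3, CH2Cl2, rt) returns the route to 17.

**Further compounds**

F1 | step 10 | (3S)-4-bromo-1-(6,6-dimethylcyclohex-1-en-1-yl)-3,4-dimethyl-5-(2,3,5,6-tetramethoxyphenyl)pentan-1-one (C4 epimers) | COc1cc(OC)c(OC)c(CC(C)(Br)[C@@H](C)CC(=O)C2=CCCCC2(C)C)c1OC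
F2 | step 11 | (3S,4R,4aR,8aS)-3,4,8,8-tetramethyl-4-(2,3,5,6-tetramethoxybenzyl)octahydronaphthalen-1(2H)-one (trans-fused) | COc1cc(OC)c(OC)c(C[C@@]2(C)[C@@H]3CCCC(C)(C)[C@H]3C(=O)C[C@@H]2C)c1OC
F3 | step 11 | (1S,3S,4R,4aR,8aS)-3,4,8,8-tetramethyl-4-(2,3,5,6-tetramethoxybenzyl)decahydronaphthalen-1-ol (axial alcohol) | COc1cc(OC)c(OC)c(C[C@@]2(C)[C@@H]3CCCC(C)(C)[C@H]3[C@@H](O)C[C@@H]2C)c1OC
F4 | step 9 | 6,6-dimethylcyclohex-1-ene-1-carbaldehyde | O=CC1=CCCCC1(C)C
F5 | step 9 | (3S)-1-(6,6-dimethylcyclohex-1-en-1-yl)-3-methyl-4-(2,3,5,6-tetramethoxybenzyl)pent-4-en-1-ol (C1 epimers) | COc1cc(OC)c(OC)c(CC(=C)[C@@H](C)CC(O)C2=CCCCC2(C)C)c1OC
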